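Target is what we read, and each unit of it is substrate turned, so we take [substrate] in each run as the charge minus the reading, bound substrate counted.

common to all: free catalyst 0.00750 M

| run | substrate | time |
|---|---|---|
| midnight | 0.150 M |  |
| winter | 0.450 M |  |
| dusk | 0.0600 M | 6.0 min |

| run | time / min | [target] / M |
|---|---|---|
| midnight run | 0.24 | 0.0057 |
| midnight run | 0.46 | 0.0092 |
| midnight run | 0.87 | 0.0185 |
| midnight run | 1.7 | 0.0313 |
| midnight run | 3.2 | 0.0504 |
| midnight run | 6.0 | 0.0711 |
| winter run | 0.24 | 0.0144 |
| winter run | 0.46 | 0.0280 |
| winter run | 0.87 | 0.0530 |
| winter run | 1.7 | 0.0994 |
| winter run | 3.2 | 0.1707 |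
| winter run | 6.0 | 0.2630 |

(readings scatter by 4 × 10⁻⁴ M)

- reaction order in [substrate] at the outset, round the charge of the midnight run, defined at two percent of the substrate turned into target (one fixed amount of target, the same in the runs compared)
- target in the dusk run at 6.0 min, as a share of the substrate charged

- Overall: substrate -> target, with free catalyst as catalyst.
- Constant volume, constant temperature.
- The analysis sees a species whether free or bound.
- An order is taken over about fifteen percent of the charge, up and down.

We read the last two rows of each table. Across such a window we take the running constant: the logarithm of [substrate] at its start over [substrate] at its end, divided by its length. This is a pseudo-first-order constant, and a first-order flask keeps it the same in every window.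

In the winter run the last window gives 0.143 min⁻¹ at a mean [substrate] of 0.233 M. In the midnight run it gives 0.0832 min⁻¹ at 0.0892 M, which is lower.

Column against column, then, over the same stretch of time, the constant is lower in the run with the lower [substrate]. We call the loss per unit of [substrate] between these two windows the sag, 0.417 M⁻¹ min⁻¹.

We treat the dusk run as a small correction to the midnight window, and we assume that the sag holds below that window. The dusk charge stands 0.0292 M below the mean [substrate] of the midnight window, so the sag takes off 0.0122 min⁻¹. That leaves 0.0710 min⁻¹ for the dusk run. Held over 6.0 min, this constant gives an estimate of 34.7% of the dusk charge turned, and that is our own reckoning.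

The forecast gives an order of 1.05 and a dusk share of 30%, on this ground: “Low substrate is what hurts”. Its share is lower than ours.

The dusk run gives 29.3% of its charge as target at 6.0 min, and the order at the outset, round the midnight charge, is 1.5.

    free catalyst + substrate ⇌ catalyst-substrate complex, settled at all times (15.10 M⁻¹)
    catalyst-substrate complex + substrate ⇌ doubly bound catalyst, settled at all times (5.870 M⁻¹)
    doubly bound catalyst → target + catalyst-substrate complex (12.66 min⁻¹)
    free catalyst → spent catalyst (0.6840 min⁻¹)
    2 free catalyst ⇌ resting dimer, settled at all times (1260 M⁻¹)

At one fixed amount of target, the winter rate is 2.8 times the midnight rate. From charge to 6.0 min, the dusk run's running constant is 0.0578 min⁻¹, lower than the 0.0710 min⁻¹ we reckoned. The same sag, read up at the midnight charge, gives 0.109 min⁻¹, hence an estimated half-time of 6.36 min. In the midnight run, target comes to half the substrate charged at 6.96 min.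

The data were computed from invented constants, noise included.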